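Numbering used throughout: decalin carbons C1–C10 (ring A = C1–C5 and C10, ring B = C5–C10, with C5 and C10 the fusion atoms); C11 is the methylene on C8; ring C is C1′ (carbinol carbon bearing CO2Me), C2′ (=CH), C3′ (C–OMe), C4′ (C=O), C5′ (CH–C11). β is the face of the C5 methyl group, α the opposite face.

## Analysis of the target

Dysidenone B (28) is a trans-fused Δ3-octalin joined through C11 at C8 to ring C, a 4-hydroxy-4-carbomethoxy-2-methoxycyclopent-2-enone. The decalin carries four contiguous stereocentres: quaternary C5 (Me β), C10 (H α), C9 (Me β, therefore 1,3-syn-diaxial to the C5 methyl) and quaternary C8 (Me α and axial, C11 β and equatorial). Ring C adds the tertiary carbinol C1′ and the methine C5′, with C11 trans to the hydroxyl and cis to the ester; C11 insulates these two centres from the decalin, so the bicycle cannot relay their configuration. Sensitive groups are the β-hydroxy ketone (retro-aldol, epimerisable C5′), the α-methoxy enone, the methyl ester, and the C3=C4 alkene beside quaternary C5, which invites a 1,2-methyl shift under cationic conditions. The synthesis is hard because the equatorial C8–C11 bond is the one that axial enolate alkylation or conjugate addition would not make, the C9 methyl sits on the more crowded face, and two quaternary carbons flank ring B. The structural feature that the plan uses is that ring A holds the quaternary C5 methyl next to the vinylic C4 methyl, C8 carries a second methyl, and C6 and C9 can both be carbonyl carbons. Ring B is therefore the skeleton of 2,5-dimethyl-1,4-benzoquinone (4) with C5=C10 as one of its alkenes, and C1–C4 with the C4 methyl are a pentadiene. A cycloaddition between the two forms C4–C5 and C1–C10, closes ring A and fixes C5, from which every other decalin centre is derived.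

## Retrosynthetic reasoning

**Ring C (28 ⇒ 26 ⇒ 25).** The C1′–C5′ bond is cut as an aldol bond, giving the acyclic cis-enedione keto ester 25. This is the one ring C bond whose formation creates the tertiary carbinol and the β-hydroxy ketone together at the very end, so neither has to survive earlier steps. The forward cyclisation must choose the face of the C1′ ketone under catalyst control. C5′, being α to the ketone, is then corrected from epimer 26 by kinetic protonation.

**Unmasking the enedione (25 ⇒ 23).** The cis-2-ene-1,4-dione of 25 is the oxidation product of a 2,5-disubstituted furan. Going back to furan 23 replaces three reactive carbonyl groups by one robust aromatic ring. The forward oxidation must take the furan and spare C3=C4.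

**Attaching the furan (23 ⇒ 21 ⇒ 17 + 20).** The ester carbon is removed from the furan α position (21). The bond between C5′ and the furan carbon that becomes C4′ is then cut, giving iodide 17 and furyllithium 20, which comes from 19 and 18. The cut sits next to an unhindered primary carbon; a cut closer to C8 would demand substitution at a neopentyl centre. The methoxy group steers both metalations.

**Quaternary C8 (17 ⇒ 16 ⇒ 15 ⇒ 14 ⇒ 12).** C8–C11 is cut as the bond formed in a [3,3] shift from the C6 oxygen of allylic alcohol 12. An intramolecular, suprafacial transfer is chosen because it delivers carbon to the β, equatorial position of C8, which intermolecular axial attack would not do. The C6 oxygen is the former quinone carbonyl, so no extra handle is needed. The forward sequence must then saturate C6=C7 without touching C3=C4 and reduce the two-carbon arm to the iodide.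

**Ring A and the C6 carbinol (12 ⇒ 11 ⇒ 10 ⇒ 9 ⇒ 8).** The cycloaddition leaves oxygen on C2 and unsaturation at C2=C3, whereas 28 needs C3=C4 and no oxygen. Isomerising a C2=C3 alkene is not reliable, because the double bond can equally walk towards C1 and C10. Instead the silyl enol ether of 8 is dehydrogenated to enone 9, which places the alkene at C3=C4 regiospecifically. Both enone carbonyls are reduced (10), the unhindered C2 alcohol is acetylated (11) and removed by allylic hydrogenolysis (12). Making C4 planar before the C6 reduction also frees the α face of C6 for hydride.

**C9 methyl (8 ⇒ 7 ⇒ 6).** The C9–CH3 bond is traced to methylenation of the C9 ketone of 6 and hydrogenation of 7 from the α face. This is done while C8 is still sp2, so that only the C5 methyl differentiates the two faces.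

**Ring fusion (6 ⇒ 5).** The trans fusion is traced to the cis adduct 5 by epimerisation at C10, the only enolisable position of ring B.

**Ring A (5 ⇒ 3 + 4; 3 ⇒ 1).** C4–C5 and C1–C10 are cut together as a [4+2] cycloaddition between diene 3 and quinone 4. This is the only disconnection that makes the quaternary C5 next to the C4 methyl from two commercial four- and six-carbon pieces and sets the absolute configuration catalytically. Diene 3 is the silyl dienol ether of enone 1.

## Alternatives that were turned down

**Alternative 1:** Ring B is opened at C8–C9.
- Forward step: the trans-fused δ-lactone A2 (ring oxygen on C6, lactone carbonyl attached to C9, an (E)-trisubstituted alkenyl group on C6) is enolised and O-silylated. An Ireland–Claisen rearrangement then forms C8–C9 and contracts the lactone to the carbocyclic acid A1.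
- For it: the lactone ring forces a boat array, so alkene geometry and C6 configuration fix C8 and C9 together. The C8 side chain arrives as a protected 2-hydroxyethyl group, the same handle as alcohol 16. No pseudoequatorial Claisen and no face-selective hydrogenation at C9 are needed. On these two points it is stronger than the chosen route.
- Against it: A2 already contains ring A with C5, C10 and C6 defined, so the quaternary C5 must be made enantioselectively by a separate sequence that the key step does nothing for. The E-alkene must be built with geometric purity on a hindered carbinol. The C9 carboxyl must be taken down to a methyl group at a neopentyl position (about three steps). C6=C7 must still be saturated beside C3=C4.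
- Comparison: the chosen strategy spends its key step on ring A and the absolute configuration, two steps from commercial materials, and takes ring B ready-made from 4. In place of concerted C8/C9 control it offers a short approach in which the risk sits in step 2 and not in a long precursor synthesis.

**Alternative 2:** Ring C is disconnected at C1′–C2′, the two alkene termini of a cross-conjugated dienone.
- Forward step: the 2-methoxy dienone A4, chelated through its ketone and methoxy oxygens by Cu(OTf)2 carrying a chiral bis(oxazoline), undergoes a polarised Nazarov 4π-conrotatory closure to cyclopentenone A3. Hydroxylation at C1′ would then give 28.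
- For it: the donor and acceptor substituents make the closure catalytic and regiodefined. Hydroxylation of the C1′ ester enolate anti to the C5′ substituent gives the trans hydroxyl/C11 relationship directly, which is at least as well founded as the kinetic protonation of step 19.
- Against it: the step concerns ring C only and leaves the four contiguous decalin centres, the real difficulty, untouched. A4 must be assembled on the finished decalin at a neopentyl methylene, no shorter than the furan sequence. The electrocyclisation sets only C1′, an acidic methine that is made planar again for the hydroxylation, and C5′ is set by protonation. The configuration of ring C relative to the decalin therefore ends up resting on an epimerisable centre.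
- Comparison: the chosen route uses its catalyst-controlled key step on the decalin and fixes ring C at the quaternary carbinol C1′, which cannot epimerise. The Nazarov closure could replace the endgame but not the strategy.

**Alternative 3:** Both rings are disconnected at once at C1–C2 and C5–C10.
- Forward step: the acyclic trienone A6 (vinyl ketone C10=C1 with the C9 carbonyl, silyloxydiene C2=C3–C4(OSi)=C5, quaternary C8 in the tether) cyclises in an intramolecular Diels–Alder reaction. Base equilibration at C10 gives the trans-decalone silyl enol ether A5.
- For it: two rings and the quaternary C5 form in one step. C8 is already quaternary and carries an allyl handle. The silyl enol ether lies at C3=C4, so the vinylic C4 methyl would come from triflation and methyl cross-coupling without the detour of steps 6–9. This is a clear advantage for ring A.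
- Against it: the acyclic α-quaternary C8 must first be made enantioselectively. It must then dictate C5 across a flexible four-atom tether with only weak conformational preferences. The fully substituted diene terminus needs defined geometry and slows the cycloaddition. The C9 ketone ends up between quaternary C8 and C10, which makes methylenation and face-selective hydrogenation harder than in steps 4 and 5. A6 also needs a longer linear preparation than the two steps to 5.
- Comparison: the chosen route gives up the neat ring A endgame. It gains an intermolecular, catalyst-controlled key step from commercial partners in which C5 is set directly and C8 is set later by intramolecular chirality transfer.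

Key step: step 2

Assumption: the sense of induction of the chiral catalyst of step 2 is taken from its accepted face-selection model; should it give the mirror-image sense, its enantiomeric ligand, equally available, is used with no other change. For step 18 both ligand enantiomers are available, and the one that delivers 26 is chosen.

## Route

Step 1
Reactants: 1 (E)-pent-3-en-2-one
Product: 3 (E)-2-(triisopropylsilyloxy)penta-1,3-diene, via lithium dienolate 2 (not isolated)
Conditions: LDA, THF, −78 °C; then TIPSOTf, −78 → 0 °C
Reagents that add atoms: triisopropylsilyl trifluoromethanesulfonate, CC(C)[Si](OS(=O)(=O)C(F)(F)F)(C(C)C)C(C)C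
Why: Kinetic deprotonation of the methyl group gives the cross-conjugated lithium enolate, which the silyl triflate traps on oxygen (kinetic enolate O-silylation); the E alkene is not touched.

Step 2
Reactants: 3 (E)-2-(triisopropylsilyloxy)penta-1,3-diene; 4 2,5-dimethyl-1,4-benzoquinone
Product: 5 cis-fused adduct 4α,5β,8-trimethyl-2-(triisopropylsilyloxy)-10β-H-decalin-2,7-diene-6,9-dione
Conditions: (S)-3,3-diphenyl-1-(o-tolyl)tetrahydro-1H,3H-pyrrolo[1,2-c][1,3,2]oxazaborole (20 mol%) protonated with Tf2NH (20 mol%), CH2Cl2, −78 → −50 °C
Reagents that add atoms: none
Why: Coordination of the cationic boron to the C6 carbonyl oxygen of 4 (the carbonyl whose α-carbon carries the methyl group) lowers the LUMO of the C5=C10 bond, and the diene adds in a concerted but asynchronous [4+2] process in which the C1–C10 bond leads and the C4–C5 bond follows. The closest known reaction type is the oxazaborolidinium-catalysed enantioselective Diels–Alder reaction of 2,5-disubstituted 1,4-benzoquinones with 2-silyloxy-1,3-dienes. Ring A is closed in this step as an intermolecular six-membered annulation, both new σ bonds (C1–C10 and C4–C5) forming on one face of the quinone. C5 and C10 are cis because the addition is suprafacial on the dienophile, and their absolute configuration is set by the catalyst, whose aryl group covers one face of the bound enone. C4 is set relative to C5 by the endo transition state together with the E geometry of the diene (C4 methyl trans to the C5 methyl). The regiochemistry needed is secured because the 2-silyloxy and 4-methyl donors both make C1 the nucleophilic terminus, while C10, β to the activated carbonyl and unsubstituted, is the electrophilic carbon, so the methyl-bearing terminus ends on C5. Site selectivity is no issue, the two C=C bonds of 4 being equivalent, and 5 is a poorer, more hindered dienophile than 4, so a second addition is not expected. C4 is made planar in step 6, so any exo adduct converges later.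

Step 3
Reactants: 5 cis-fused adduct
Product: 6 trans-fused adduct 4α,5β,8-trimethyl-2-(triisopropylsilyloxy)-10α-H-decalin-2,7-diene-6,9-dione
Conditions: DBU (0.2 equiv), CH2Cl2, 23 °C
Reagents that add atoms: none
Why: Base-mediated epimerisation through the C9 enolate; C10 is the only enolisable position of ring B (C5 is quaternary), and equilibration should favour the trans-fused isomer, in which the C4 and C5 methyl groups are anti and ring A no longer folds under ring B.

Step 4
Reactants: 6 trans-fused adduct
Product: 7 4α,5β,8-trimethyl-9-methylene-2-(triisopropylsilyloxy)-10α-H-decalin-2,7-dien-6-one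
Conditions: Cp2Ti(μ-Cl)(μ-CH2)AlMe2 (1.05 equiv), pyridine (cat.), THF–toluene, −40 → 0 °C
Reagents that add atoms: μ-chloro-μ-methylene-bis(cyclopentadienyl)titanium dimethylaluminium, C[Al-]1(C)C[Ti]([Cl+]1)(C1C=CC=C1)C1C=CC=C1
Why: Titanium methylidene carbonyl olefination ([2+2] addition and cycloreversion) is non-basic, so C10 is not disturbed; C9 reacts in preference to C6, which is neopentyl (quaternary C5, peri C4 methyl) and is the vinylogous carbonyl of the C8 methyl.

Step 5
Reactants: 7 9-methylene dienone
Product: 8 4α,5β,8,9β-tetramethyl-2-(triisopropylsilyloxy)-10α-H-decalin-2,7-dien-6-one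
Conditions: H2 (1 atm), RhCl(PPh3)3 (5 mol%), benzene, 23 °C
Reagents that add atoms: none
Why: Homogeneous rhodium hydrogenation reduces the 1,1-disubstituted exocyclic alkene of the dienone and leaves the trisubstituted enone and the silyl enol ether; hydrogen is delivered to the α face of C9, away from the 1,3-related axial C5 methyl, which places the new methyl β.

Step 6
Reactants: 8 silyl enol ether
Product: 9 4,5β,8,9β-tetramethyl-10α-H-decalin-3,7-diene-2,6-dione
Conditions: Pd(OAc)2 (1.2 equiv), MeCN–CH2Cl2, 40 °C
Reagents that add atoms: none
Why: Saegusa oxidation: divalent palladium bonds to C3 of the silyl enol ether and β-hydride elimination can only take the C4 hydrogen, so the alkene is placed at C3=C4 regiospecifically and C4 becomes planar.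

Step 7
Reactants: 9 bis-enone
Product: 10 4,5β,8,9β-tetramethyl-10α-H-decalin-3,7-diene-2β,6β-diol
Conditions: NaBH4, CeCl3·7H2O, MeOH, −78 → 0 °C
Reagents that add atoms: none
Why: Luche 1,2-reduction of both enone carbonyls; at C6 hydride adds along the axial α trajectory, anti to the adjacent axial C5 methyl and unhindered now that C4 is planar, giving the equatorial 6β-alcohol (the C2 centre, expected mainly β, is removed in step 9).

Step 8
Reactants: 10 diol
Product: 11 6β-hydroxy-4,5β,8,9β-tetramethyl-10α-H-decalin-3,7-dien-2β-yl acetate
Conditions: Ac2O (1.05 equiv), pyridine, DMAP (cat.), CH2Cl2, −20 °C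
Reagents that add atoms: acetic anhydride, CC(=O)OC(C)=O
Why: Selective O-acylation: the C2 hydroxyl is an unhindered secondary alcohol, whereas the C6 hydroxyl is neopentyl and crowded by the peri C4 methyl.

Step 9
Reactants: 11 allylic acetate
Product: 12 4,5β,8,9β-tetramethyl-10α-H-decalin-3,7-dien-6β-ol
Conditions: Pd(PPh3)4 (5 mol%), LiBHEt3 (3 equiv), THF, 0 → 23 °C
Reagents that add atoms: none
Why: Palladium-catalysed allylic hydrogenolysis: zerovalent palladium ionises the acetate to a C2–C3–C4 π-allyl complex and hydride adds to the less substituted terminus C2, which keeps the trisubstituted C3=C4 alkene; the free C6 allylic alcohol is not ionised.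

Step 10
Reactants: 12 allylic alcohol
Product: 14 N,N-dimethyl-2-(4,5β,8α,9β-tetramethyl-10α-H-decalin-3,6-dien-8β-yl)acetamide, via ketene N,O-acetal 13 (not isolated)
Conditions: MeC(OMe)2NMe2 (5 equiv), xylenes, 140 °C, removal of MeOH
Reagents that add atoms: N,N-dimethylacetamide dimethyl acetal, CN(C)C(C)(OC)OC
Why: Eschenmoser–Claisen rearrangement: alcohol exchange gives the ketene N,O-acetal, whose suprafacial [3,3] shift across C6–C7=C8 transfers the β configuration of the C6–O bond to the new C8–C11 bond (C11 β, methyl α) and moves the alkene to C6=C7; the neutral conditions spare the C3=C4 alkene.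

Step 11
Reactants: 14 unsaturated amide
Product: 15 N,N-dimethyl-2-(4,5β,8α,9β-tetramethyl-10α-H-decal-3-en-8β-yl)acetamide
Conditions: TsNHNH2 (excess), NaOAc, DME–H2O, reflux
Reagents that add atoms: none
Why: Diimide reduction: concerted syn transfer of two hydrogens from HN=NH is fast for the 1,2-disubstituted C6=C7 alkene and slow for the trisubstituted C3=C4 alkene, and it causes no double-bond migration.

Step 12
Reactants: 15 saturated amide
Product: 16 2-(4,5β,8α,9β-tetramethyl-10α-H-decal-3-en-8β-yl)ethanol
Conditions: LiBHEt3 (3 equiv), THF, 0 → 23 °C; aq. NaOH
Reagents that add atoms: none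
Why: Triethylborohydride reduction of a tertiary amide proceeds with C–N cleavage to the primary alcohol.

Step 13
Reactants: 16 primary alcohol
Product: 17 8β-(2-iodoethyl)-4,5β,8α,9β-tetramethyl-10α-H-decal-3-ene
Conditions: I2, PPh3, imidazole, CH2Cl2, 0 → 23 °C
Reagents that add atoms: iodine, II
Why: Appel-type iodination: activation of the alcohol on phosphorus and SN2 displacement by iodide at the unhindered primary carbon.

Step 14
Reactants: 18 3-bromofuran
Product: 19 3-methoxyfuran
Conditions: NaOMe, CuBr (10 mol%), MeOH–NMP, 100 °C
Reagents that add atoms: sodium methoxide, [Na+].[O-]C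
Why: Copper-mediated Ullmann-type methoxylation of the heteroaryl bromide.

Step 15
Reactants: 19 3-methoxyfuran; 17 primary iodide
Product: 21 3-methoxy-2-[2-(4,5β,8α,9β-tetramethyl-10α-H-decal-3-en-8β-yl)ethyl]furan, via 3-methoxy-2-furyllithium 20 (not isolated)
Conditions: 19 (3 equiv), n-BuLi, THF, −78 → 0 °C; then 17, DMPU, −78 → 23 °C
Reagents that add atoms: none
Why: Lithiation at furan C2, the α position ortho to the methoxy group, followed by SN2 alkylation of the furyllithium by the primary iodide (heteroaryllithium alkylation).

Step 16
Reactants: 21 2-alkyl-3-methoxyfuran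
Product: 23 methyl 4-methoxy-5-[2-(4,5β,8α,9β-tetramethyl-10α-H-decal-3-en-8β-yl)ethyl]furan-2-carboxylate, via 5-lithiofuran 22 (not isolated)
Conditions: n-BuLi, THF, −78 → 0 °C; then inverse addition to ClCO2Me, −78 °C
Reagents that add atoms: methyl chloroformate, COC(=O)Cl
Why: Deprotonation at the remaining furan α position and C-acylation of the furyllithium (metalation–carboxylation); no other C–H of 21 is comparably acidic.

Step 17
Reactants: 23 furoate
Product: 25 methyl (3E)-4-methoxy-2,5-dioxo-7-(4,5β,8α,9β-tetramethyl-10α-H-decal-3-en-8β-yl)hept-3-enoate (carbonyl groups cis), via furan endoperoxide 24 (not isolated)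
Conditions: O2, hν, methylene blue (cat.), CH2Cl2, −78 °C; then Me2S, −78 → 23 °C
Reagents that add atoms: dioxygen, O=O
Why: Furan photooxygenation: [4+2] addition of singlet oxygen across the two furan α carbons and reduction of the endoperoxide unmask the cis-enedione; the donor-substituted furan should react much faster than the hindered C3=C4 alkene would by the ene pathway.

Step 18
Reactants: 25 cis-enedione keto ester
Product: 26 C5′ epimer of dysidenone B (C11 cis to the C1′ hydroxyl)
Conditions: Cu(OTf)2 (10 mol%), 2,2′-(propane-2,2-diyl)bis(4-tert-butyl-4,5-dihydrooxazole) (11 mol%, using the enantiomer that gives 1′R), i-Pr2NEt (10 mol%), 4 Å MS, CH2Cl2, −20 °C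
Reagents that add atoms: none
Why: Proposed new method: the α-keto ester of 25 should chelate the divalent copper bis(oxazoline) complex through its two adjacent carbonyl oxygens, the amine reversibly generates the enol(ate) of the C4′ ketone at C5′, and this attacks the bound C1′ ketone in a 5-(enolendo)-exo-trig aldol closure on the face left open by the tert-butyl groups, so that the quaternary carbinol C1′ is set by the catalyst (the decalin is too remote to help); the closest known reaction types are the base-mediated cyclisation of furan-derived cis-2-ene-1,4-diones to 4-hydroxycyclopent-2-enones and the copper bis(oxazoline)-catalysed enantioselective additions (Mukaiyama aldol, carbonyl-ene) to chelated α-keto esters; C5′ is expected to settle under these equilibrating conditions mainly as the epimer with C11 cis to the hydroxyl and is corrected in step 19.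

Step 19
Reactants: 26 C5′ epimer
Product: 28 dysidenone B, via dilithium alkoxide–enolate 27 (not isolated)
Conditions: LiHMDS (2.2 equiv), THF, −78 °C; then AcOH in THF, −78 °C
Reagents that add atoms: none
Why: Deprotonation and kinetic reprotonation (kinetic ketonisation): the planar C5′ enolate should be protonated from the face of the small C1′ oxygen function and not from the ester face, which puts H5′ cis to the hydroxyl and C11 cis to the ester; the dianion cannot undergo retro-aldol cleavage, so C1′ is not at risk.

## Compound list

1 | (E)-pent-3-en-2-one | C/C=C/C(C)=O | starting material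
2 | lithium (E)-penta-1,3-dien-2-olate | [Li]OC(=C)/C=C/C | intermediate (not isolated)
3 | (E)-2-(triisopropylsilyloxy)penta-1,3-diene | C=C(O[Si](C(C)C)(C(C)C)C(C)C)/C=C/C | intermediate
4 | 2,5-dimethyl-1,4-benzoquinone | CC1=CC(=O)C(C)=CC1=O | starting material
5 | cis-fused adduct, 4α,5β,8-trimethyl-2-(triisopropylsilyloxy)-10β-H-decalin-2,7-diene-6,9-dione | CC1=CC(=O)[C@]2(C)[C@H](C)C=C(O[Si](C(C)C)(C(C)C)C(C)C)C[C@@H]2C1=O | intermediate
6 | trans-fused adduct, 4α,5β,8-trimethyl-2-(triisopropylsilyloxy)-10α-H-decalin-2,7-diene-6,9-dione | CC1=CC(=O)[C@]2(C)[C@H](C)C=C(O[Si](C(C)C)(C(C)C)C(C)C)C[C@H]2C1=O | intermediate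
7 | 4α,5β,8-trimethyl-9-methylene-2-(triisopropylsilyloxy)-10α-H-decalin-2,7-dien-6-one | CC1=CC(=O)[C@]2(C)[C@H](C)C=C(O[Si](C(C)C)(C(C)C)C(C)C)C[C@H]2C1=C | intermediate
8 | 4α,5β,8,9β-tetramethyl-2-(triisopropylsilyloxy)-10α-H-decalin-2,7-dien-6-one | CC1=CC(=O)[C@]2(C)[C@H](C)C=C(O[Si](C(C)C)(C(C)C)C(C)C)C[C@H]2[C@H]1C | intermediate
9 | 4,5β,8,9β-tetramethyl-10α-H-decalin-3,7-diene-2,6-dione | CC1=CC(=O)[C@]2(C)C(C)=CC(=O)C[C@H]2[C@H]1C | intermediate
10 | 4,5β,8,9β-tetramethyl-10α-H-decalin-3,7-diene-2β,6β-diol (2β epimer expected as the main one) | CC1=C[C@@H](O)[C@]2(C)C(C)=C[C@@H](O)C[C@H]2[C@H]1C | intermediate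
11 | 6β-hydroxy-4,5β,8,9β-tetramethyl-10α-H-decalin-3,7-dien-2β-yl acetate | CC1=C[C@@H](O)[C@]2(C)C(C)=C[C@@H](OC(C)=O)C[C@H]2[C@H]1C | intermediate
12 | 4,5β,8,9β-tetramethyl-10α-H-decalin-3,7-dien-6β-ol | CC1=C[C@@H](O)[C@]2(C)C(C)=CCC[C@H]2[C@H]1C | intermediate
13 | 6β-[1-(dimethylamino)vinyloxy] ether of 12 (ketene N,O-acetal) | CC1=C[C@@H](OC(=C)N(C)C)[C@]2(C)C(C)=CCC[C@H]2[C@H]1C | intermediate (not isolated)
14 | N,N-dimethyl-2-(4,5β,8α,9β-tetramethyl-10α-H-decalin-3,6-dien-8β-yl)acetamide | CN(C)C(=O)C[C@@]1(C)C=C[C@]2(C)C(C)=CCC[C@H]2[C@H]1C | intermediate
15 | N,N-dimethyl-2-(4,5β,8α,9β-tetramethyl-10α-H-decal-3-en-8β-yl)acetamide | CN(C)C(=O)C[C@@]1(C)CC[C@]2(C)C(C)=CCC[C@H]2[C@H]1C | intermediate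
16 | 2-(4,5β,8α,9β-tetramethyl-10α-H-decal-3-en-8β-yl)ethanol | OCC[C@@]1(C)CC[C@]2(C)C(C)=CCC[C@H]2[C@H]1C | intermediate
17 | 8β-(2-iodoethyl)-4,5β,8α,9β-tetramethyl-10α-H-decal-3-ene | ICC[C@@]1(C)CC[C@]2(C)C(C)=CCC[C@H]2[C@H]1C | intermediate
18 | 3-bromofuran | Brc1ccoc1 | starting material
19 | 3-methoxyfuran | COc1ccoc1 | intermediate
20 | 3-methoxy-2-furyllithium | [Li]c1occc1OC | intermediate (not isolated)
21 | 3-methoxy-2-[2-(decal-3-en-8β-yl)ethyl]furan (decalin as in 17) | COc1ccoc1CC[C@@]2(C)CC[C@]3(C)C(C)=CCC[C@H]3[C@H]2C | intermediate
22 | 5-lithio derivative of 21 | COc1cc([Li])oc1CC[C@@]2(C)CC[C@]3(C)C(C)=CCC[C@H]3[C@H]2C | intermediate (not isolated)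
23 | methyl 4-methoxy-5-[2-(decal-3-en-8β-yl)ethyl]furan-2-carboxylate (decalin as in 17) | COC(=O)c1cc(OC)c(CC[C@@]2(C)CC[C@]3(C)C(C)=CCC[C@H]3[C@H]2C)o1 | intermediate
24 | 2,5-endoperoxide of furan 23 (bridgehead configuration not controlled) | COC(=O)C12C=C(OC)C(CC[C@@]3(C)CC[C@]4(C)C(C)=CCC[C@H]4[C@H]3C)(OO1)O2 | intermediate (not isolated)
25 | methyl (3E)-4-methoxy-2,5-dioxo-7-(decal-3-en-8β-yl)hept-3-enoate, the two ketone groups cis on the alkene | COC(=O)C(=O)/C=C(OC)\C(=O)CC[C@@]1(C)CC[C@]2(C)C(C)=CCC[C@H]2[C@H]1C | intermediate
26 | C5′ epimer of dysidenone B (C11 cis to the C1′ hydroxyl) | COC(=O)[C@@]1(O)C=C(OC)C(=O)[C@@H]1C[C@@]1(C)CC[C@]2(C)C(C)=CCC[C@H]2[C@H]1C | intermediate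
27 | dilithium C1′-alkoxide C4′-enolate of 26 | COC(=O)[C@@]1([O-])C=C(OC)C([O-])=C1C[C@@]1(C)CC[C@]2(C)C(C)=CCC[C@H]2[C@H]1C.[Li+].[Li+] | intermediate (not isolated)
28 | dysidenone B | COC(=O)[C@@]1(O)C=C(OC)C(=O)[C@H]1C[C@@]1(C)CC[C@]2(C)C(C)=CCC[C@H]2[C@H]1C | target

## Step count and least certain steps

Total step count: 19. Longest linear sequence: 18 (steps 1–13 and 15–19); step 14 is a one-step side branch.

**Step 18 (proposed new method).** The likely failure is poor facial discrimination at C1′. It would arise if the amine-promoted closure runs through copper-free substrate, or if the copper binds the methoxy ketone or the 1,4-dicarbonyl site instead of the α-keto ester. Aldol reversibility would also erode selectivity. Fallback with known chemistry: starting from 25, the cyclisation is run with a catalytic amine base alone, the established closure of furan-derived cis-enediones to 4-hydroxycyclopent-2-enones. This should give 26 together with the ring C diastereomer of inverted C1′ configuration F1. The two are separated by chromatography, and F1 is returned to the same base, where retro-aldol opening to 25 re-equilibrates it. The route is rejoined at 26.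

**Step 2 (key step).** The likely failure is insufficient enantioface selection. The second bond must form at the methyl-bearing C5 next to the C4 methyl, which slows the catalysed pathway and lets an uncatalysed background reaction compete. Fallback: starting from 3 and 4, the cycloaddition is run without the chiral catalyst (thermally in toluene), which gives 5 together with the enantiomer of the adduct F2. The racemate is resolved by preparative chromatography on a chiral stationary phase, and the route is rejoined at 5.

**Step 10.** The likely failure is elimination to a diene or return of the alcohol instead of rearrangement. The C6–O bond is pseudoequatorial in the locked half-chair and poorly aligned with the alkene, and the new bond forms next to the β methyl on C9. Fallback: starting from 12, the hindered alcohol is acetylated to the 6β-acetate F3. Enolisation with LDA and trapping with TBSCl gives the silyl ketene acetal F4, which undergoes the Ireland–Claisen rearrangement below 60 °C through a boat array to the silyl ester F5. Work-up gives the unsaturated acid F6, diimide reduction gives the saturated acid F7, and LiAlH4 reduction rejoins the route at 16.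

**Step 6.** The likely failure is slow β-hydride elimination, because the only hydrogen that can become syn to palladium (C4–H, β) lies on the face shielded by the C5 methyl. Protodemetalation to the saturated C2 ketone would then compete. Fallback: starting from 8, the silyl enol ether is selenenylated with PhSeCl to the 3-phenylseleno ketone F8, whose C3 centre can epimerise. Oxidation with H2O2 and selenoxide syn-elimination rejoin the route at 9.

**Step 19.** The likely failure is loss of facial control in the proton transfer, either by protonation from the ester face or by O-protonation followed by equilibration, which returns 26. Fallback: starting from 26, C5′ is equilibrated with catalytic DBU, 28 is separated from 26 by chromatography and 26 is recycled. No new compound is involved and the route ends at 28.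

**Step 3.** The likely failure is an incomplete or unfavourable cis/trans equilibrium at C10, giving mixtures. Fallback: starting from 5, deprotonation with LiHMDS at −78 °C gives the C9 lithium enolate F9. Kinetic protonation with a hindered phenol from the α face, anti to the adjacent C5 methyl, rejoins the route at 6.

## Further compounds

F1 | step 18 | ring C diastereomer of 26 with inverted C1′ (1′,5′-bis-epimer of 26) | COC(=O)[C@]1(O)C=C(OC)C(=O)[C@H]1C[C@@]1(C)CC[C@]2(C)C(C)=CCC[C@H]2[C@H]1C
F2 | step 2 | enantiomer of adduct 5 | CC1=CC(=O)[C@@]2(C)[C@@H](C)C=C(O[Si](C(C)C)(C(C)C)C(C)C)C[C@H]2C1=O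
F3 | step 10 | 6β-acetate of 12 | CC1=C[C@@H](OC(C)=O)[C@]2(C)C(C)=CCC[C@H]2[C@H]1C
F4 | step 10 | tert-butyldimethylsilyl ketene acetal of F3 | CC1=C[C@@H](OC(=C)O[Si](C)(C)C(C)(C)C)[C@]2(C)C(C)=CCC[C@H]2[C@H]1C
F5 | step 10 | tert-butyldimethylsilyl 2-(4,5β,8α,9β-tetramethyl-10α-H-decalin-3,6-dien-8β-yl)acetate | CC(C)(C)[Si](C)(C)OC(=O)C[C@@]1(C)C=C[C@]2(C)C(C)=CCC[C@H]2[C@H]1C
F6 | step 10 | 2-(4,5β,8α,9β-tetramethyl-10α-H-decalin-3,6-dien-8β-yl)acetic acid | OC(=O)C[C@@]1(C)C=C[C@]2(C)C(C)=CCC[C@H]2[C@H]1C
F7 | step 10 | 2-(4,5β,8α,9β-tetramethyl-10α-H-decal-3-en-8β-yl)acetic acid | OC(=O)C[C@@]1(C)CC[C@]2(C)C(C)=CCC[C@H]2[C@H]1C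
F8 | step 6 | 4α,5β,8,9β-tetramethyl-3-(phenylseleno)-10α-H-decal-7-ene-2,6-dione (C3 epimers) | CC1=CC(=O)[C@]2(C)[C@H](C)C([Se]c3ccccc3)C(=O)C[C@H]2[C@H]1C
F0 | step 19 | none | none
F9 | step 3 | C9 lithium enolate of adduct 5 | CC1=CC(=O)[C@]2(C)[C@H](C)C=C(O[Si](C(C)C)(C(C)C)C(C)C)CC2=C1O[Li]
A1 | alternative 1 | ring B cyclohexene C9 carboxylic acid with the C8 2-(silyloxy)ethyl chain | OC(=O)[C@@H]1[C@@H]2CCC=C(C)[C@@]2(C)C=C[C@]1(C)CCO[Si](C)(C)C(C)(C)C
A2 | alternative 1 | trans-fused δ-lactone with the (E)-alkenyl group on C6 | O=C1C[C@@H]2CCC=C(C)[C@@]2(C)[C@@H](/C=C(\C)CCO[Si](C)(C)C(C)(C)C)O1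
A3 | alternative 2 | trans-4-carbomethoxy-2-methoxy-5-alkylcyclopent-2-enone | COC(=O)[C@@H]1C=C(OC)C(=O)[C@H]1C[C@@]1(C)CC[C@]2(C)C(C)=CCC[C@H]2[C@H]1C
A4 | alternative 2 | 2-methoxy cross-conjugated dienone ester | C=C(OC)C(=O)/C(C[C@@]1(C)CC[C@]2(C)C(C)=CCC[C@H]2[C@H]1C)=C/C(=O)OC
A5 | alternative 3 | trans-decalone silyl enol ether | C=CC[C@@]1(C)CC[C@]2(C)C(O[Si](C)(C)C(C)(C)C)=CCC[C@H]2C1=O
A6 | alternative 3 | acyclic trienone with the silyloxydiene and the quaternary C8 | C=CC[C@@](C(=O)C=C)(C)CC/C(C)=C(/C=C)O[Si](C)(C)C(C)(C)C
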